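**Retrosynthetic overview**
1. The 1,2-diol of the target is unmasked last from an isopropylidene ketal (compound 7).
2. Key disconnection: the methine–(indol-3-yl) bond, made by Friedel–Crafts alkylation of indole with a 2-indolylmethyl cation that carries the dioxolane stereocentre.
3. That cation is released by acid ring-opening of a tetrahydropyrano[3,4-b]indole (compound 4); the opening also returns the 2-hydroxyethyl arm.
4. Compound 4 comes from an oxa-Pictet–Spengler reaction of tryptophol with (R)-glyceraldehyde acetonide, which supplies the carbinol centre; the methine centre follows by 1,2-induction.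
5. Ring order: both indoles and the dioxolane are bought; only the temporary pyran ring is formed (step 1) and opened (step 2).

Assumption: (R)-glyceraldehyde acetonide 2 is taken as a commercial reagent and used freshly distilled. The route has not been run; the sense of induction in step 2 is a model-based prediction.

**Step 1**
Reactants: 1 tryptophol [2-(1H-indol-3-yl)ethan-1-ol]; 2 (R)-2,2-dimethyl-1,3-dioxolane-4-carbaldehyde
Product: 4 1-[(4R)-2,2-dimethyl-1,3-dioxolan-4-yl]-1,3,4,9-tetrahydropyrano[3,4-b]indole (both C1 epimers), via hemiacetal 3 (not isolated)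
Conditions: 2 (1.2 equiv), CF3CO2H (0.2 equiv), 4 Å MS, CH2Cl2, 0 °C to rt
Reagents that add atoms: none
Why: The alcohol of 1 and aldehyde 2 give hemiacetal 3, which loses water under acid and is closed by indole C2 in an oxa-Pictet–Spengler reaction; the dioxolane stereocentre is untouched (anhydrous acid at low temperature avoids enolisation) and the new C1 centre forms as an epimer mixture that is erased in step 2.

**Step 2**
Reactants: 4 1-[(4R)-2,2-dimethyl-1,3-dioxolan-4-yl]-1,3,4,9-tetrahydropyrano[3,4-b]indole; 5 indole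
Product: 7 2-{2-[(S)-[(4S)-2,2-dimethyl-1,3-dioxolan-4-yl](1H-indol-3-yl)methyl]-1H-indol-3-yl}ethan-1-ol, via alkylideneindolium ion 6 (not isolated)
Conditions: 5 (3 equiv), Sc(OTf)3 (10 mol %), 4 Å MS, CH2Cl2, −20 °C to rt
Reagents that add atoms: none
Why: Sc(OTf)3 reopens the benzylic-type C1–O bond of 4 (retro-oxa-Pictet–Spengler ionisation) to ion 6 and indole C3 adds irreversibly in a Friedel–Crafts alkylation; with the dioxolane C–H eclipsing the exocyclic C=C (least allylic 1,3-strain against the ring N–H) the nucleophile enters anti to the dioxolane C–O bond (Felkin–Anh-type 1,2-induction), which sets the (S)-methine.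

**Step 3**
Reactants: 7 2-{2-[(S)-[(4S)-2,2-dimethyl-1,3-dioxolan-4-yl](1H-indol-3-yl)methyl]-1H-indol-3-yl}ethan-1-ol
Product: 8 (2S,3S)-3-[3-(2-hydroxyethyl)-1H-indol-2-yl]-3-(1H-indol-3-yl)propane-1,2-diol (Colletotryptin B)
Conditions: AcOH–H2O (4:1), 40 °C
Reagents that add atoms: none
Why: Mild aqueous-acid ketal hydrolysis frees the 1,2-diol without breaking any bond to a stereogenic carbon, and acetic acid is too weak to ionise the bis(indolyl)methane; the diol oxygens are those of the ketal and the oxygen of water leaves in acetone.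

**Compound list**
1 | tryptophol, 2-(1H-indol-3-yl)ethan-1-ol | OCCc1c[nH]c2ccccc12 | starting material
2 | (R)-2,2-dimethyl-1,3-dioxolane-4-carbaldehyde [(R)-glyceraldehyde acetonide] | O=C[C@H]1COC(C)(C)O1 | starting material
3 | hemiacetal [(4R)-2,2-dimethyl-1,3-dioxolan-4-yl][2-(1H-indol-3-yl)ethoxy]methanol (hemiacetal carbon undefined) | OC(OCCc1c[nH]c2ccccc12)[C@H]1COC(C)(C)O1 | intermediate
4 | 1-[(4R)-2,2-dimethyl-1,3-dioxolan-4-yl]-1,3,4,9-tetrahydropyrano[3,4-b]indole (C1 epimer mixture) | C1(OCCc2c1[nH]c1ccccc21)[C@H]1COC(C)(C)O1 | intermediate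
5 | indole | c1ccc2[nH]ccc2c1 | starting material
6 | 2-(2-{[(4S)-2,2-dimethyl-1,3-dioxolan-4-yl]methylidene}-2H-indol-1-ium-3-yl)ethan-1-olate (ring-opened zwitterion, oxygen held by scandium) | [O-]CCC1=C2C=CC=CC2=[NH+]C1=C[C@H]1COC(C)(C)O1 | intermediate
7 | 2-{2-[(S)-[(4S)-2,2-dimethyl-1,3-dioxolan-4-yl](1H-indol-3-yl)methyl]-1H-indol-3-yl}ethan-1-ol | OCCc1c([C@H](c2c[nH]c3ccccc23)[C@H]2COC(C)(C)O2)[nH]c2ccccc12 | intermediate
8 | (2S,3S)-3-[3-(2-hydroxyethyl)-1H-indol-2-yl]-3-(1H-indol-3-yl)propane-1,2-diol (Colletotryptin B) | OCCc1c([C@H](c2c[nH]c3ccccc23)[C@H](O)CO)[nH]c2ccccc12 | target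

**Total step count:** 3
**Longest linear sequence:** 3 steps (1 → 4 → 7 → 8)

**Steps most likely to fail (highest risk first)**

Step 2. The risks are sluggish C–O ionisation, partial epimerisation of the dioxolane centre through the enol ether of ion 6, and above all a facial preference that is low or opposite to the model. The minor methine epimer is removed by chromatography at the stage of 7.

The fallback reverses the roles of the two indoles and is stereocomplementary: whichever facial rule an α-dioxolanyl indolylmethyl cation obeys, the two pairings give opposite methine configurations. It sets out from compound 5 and comes back at compound 7. Indole 5, aldehyde 2 and 4-methylbenzenesulfinic acid (EtOAc, rt) condense to the sulfonyl indole 3-{[(4R)-2,2-dimethyl-1,3-dioxolan-4-yl](4-methylbenzenesulfonyl)methyl}-1H-indole F1. In(OTf)3 (10 mol %) in CH2Cl2 then ionises F1 by loss of sulfinate, and C2 of tryptophol 1 is alkylated to give 7.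

Step 1. The aldehyde 2 can enolise or oligomerise under acid, and ring closure may be slow. The fallback makes the C2–carbon bond by metalation instead of acid catalysis and also avoids the ether ionisation of step 2. It sets out from compound 1 and comes back at compound 7.
- TBSCl and imidazole in DMF give 3-[2-(tert-butyldimethylsilyloxy)ethyl]-1H-indole F2.
- n-BuLi, then CO2 (THF, −78 °C), give lithium 3-[2-(tert-butyldimethylsilyloxy)ethyl]indole-1-carboxylate F3 in the flask.
- t-BuLi lithiates C2 to give lithium 3-[2-(tert-butyldimethylsilyloxy)ethyl]-2-lithioindole-1-carboxylate F4, which adds to aldehyde 2.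
- NH4Cl work-up decarboxylates to the carbinol [(4R)-2,2-dimethyl-1,3-dioxolan-4-yl]{3-[2-(tert-butyldimethylsilyloxy)ethyl]-1H-indol-2-yl}methanol F5 (carbinol epimers, irrelevant because this carbon is ionised next).
- F5, indole 5 and Sc(OTf)3 under the conditions of step 2 give 3-{(S)-[(4S)-2,2-dimethyl-1,3-dioxolan-4-yl]{3-[2-(tert-butyldimethylsilyloxy)ethyl]-1H-indol-2-yl}methyl}-1H-indole F6.
- TBAF in THF gives 7.

Step 3. Protic acid could reionise the bis(indolyl)methane (retro-Friedel–Crafts, reclosure to a pyranoindole) before the ketal is gone. The fallback moves the ketal hydrolysis ahead of the C–C coupling and carries the diol as silyl ethers, so the last unmasking uses fluoride. It sets out from compound 4 and comes back at compound 8.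
- AcOH–H2O on 4 gives (1R)-1-(1,3,4,9-tetrahydropyrano[3,4-b]indol-1-yl)ethane-1,2-diol F7.
- TBSCl and imidazole in DMF give 1-[(1R)-1,2-bis(tert-butyldimethylsilyloxy)ethyl]-1,3,4,9-tetrahydropyrano[3,4-b]indole F8.
- Ring-opening Friedel–Crafts alkylation of indole 5 under the conditions of step 2 gives 2-{2-[(1S,2S)-2,3-bis(tert-butyldimethylsilyloxy)-1-(1H-indol-3-yl)propyl]-1H-indol-3-yl}ethan-1-ol F9.
- TBAF in THF gives 8.

**Further compounds**
F1 | step 2 | 3-{[(4R)-2,2-dimethyl-1,3-dioxolan-4-yl](4-methylbenzenesulfonyl)methyl}-1H-indole (epimers at the sulfonyl carbon) | Cc1ccc(cc1)S(=O)(=O)C(c1c[nH]c2ccccc12)[C@H]1COC(C)(C)O1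
F2 | step 1 | 3-[2-(tert-butyldimethylsilyloxy)ethyl]-1H-indole | CC(C)(C)[Si](C)(C)OCCc1c[nH]c2ccccc12
F3 | step 1 | lithium 3-[2-(tert-butyldimethylsilyloxy)ethyl]indole-1-carboxylate | [Li+].[O-]C(=O)n1cc(CCO[Si](C)(C)C(C)(C)C)c2ccccc12
F4 | step 1 | lithium 3-[2-(tert-butyldimethylsilyloxy)ethyl]-2-lithioindole-1-carboxylate | [Li+].[O-]C(=O)n1c([Li])c(CCO[Si](C)(C)C(C)(C)C)c2ccccc12
F5 | step 1 | [(4R)-2,2-dimethyl-1,3-dioxolan-4-yl]{3-[2-(tert-butyldimethylsilyloxy)ethyl]-1H-indol-2-yl}methanol (carbinol epimers) | CC(C)(C)[Si](C)(C)OCCc1c(C(O)[C@H]2COC(C)(C)O2)[nH]c2ccccc12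
F6 | step 1 | 3-{(S)-[(4S)-2,2-dimethyl-1,3-dioxolan-4-yl]{3-[2-(tert-butyldimethylsilyloxy)ethyl]-1H-indol-2-yl}methyl}-1H-indole | CC(C)(C)[Si](C)(C)OCCc1c([C@H](c2c[nH]c3ccccc23)[C@H]2COC(C)(C)O2)[nH]c2ccccc12
F7 | step 3 | (1R)-1-(1,3,4,9-tetrahydropyrano[3,4-b]indol-1-yl)ethane-1,2-diol (C1 epimer mixture of the pyran) | C1(OCCc2c1[nH]c1ccccc21)[C@H](O)CO
F8 | step 3 | 1-[(1R)-1,2-bis(tert-butyldimethylsilyloxy)ethyl]-1,3,4,9-tetrahydropyrano[3,4-b]indole | C1(OCCc2c1[nH]c1ccccc21)[C@H](O[Si](C)(C)C(C)(C)C)CO[Si](C)(C)C(C)(C)C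
F9 | step 3 | 2-{2-[(1S,2S)-2,3-bis(tert-butyldimethylsilyloxy)-1-(1H-indol-3-yl)propyl]-1H-indol-3-yl}ethan-1-ol | OCCc1c([C@H](c2c[nH]c3ccccc23)[C@H](O[Si](C)(C)C(C)(C)C)CO[Si](C)(C)C(C)(C)C)[nH]c2ccccc12
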